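## The problem

- The target is an eleven-membered humulane carbocycle (C1–C11). It carries a Z C2=C3 alkene with a methyl group on C3, an E C6=C7 alkene with a methyl group on C7, a quaternary C11 with two methyl groups, an acetate on C1 and a 4-hydroxybenzoate on C4.
- The only stereocentres are C1 (S) and C4 (R), 1,4-related across the Z alkene. Neither can be relied on to control the other, so the relative configuration has to be secured deliberately.
- The two carbinols differ sharply. C4 is an ordinary secondary allylic alcohol that can be resolved and, if necessary, inverted by substitution. C1 is neopentyl (next to C11), cannot be inverted by substitution, and gives a ketone too encumbered for dependable reagent-controlled reduction.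
- The 1,4-bis(acyloxy)-2-ene is a doubly allylic, ionisable unit. It should not meet zerovalent palladium, strong acid or hard base, the Z alkene must not isomerise, and the phenol must be free at the end. Both esters therefore belong after all C–C bond formation.
- A medium ring with two trisubstituted alkenes is best closed at a bond remote from the stereocentres, with both alkene geometries fixed beforehand. The sp2–sp3 bond C7–C8 is the natural site.
- The enabling feature is the array C1(O)–C2H=C3(CH3)–C4(O) with Z geometry. It is what results when methyl and magnesium add anti across the terminal alkyne of a C4 propargylic alkoxide (methyl to C3, metal to C2, held cis to C4 by O–Mg chelation) and the alkenylmagnesium is captured by a C1 aldehyde.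

## Retrosynthesis

**Esters (16 ⇒ 15 ⇒ 14 ⇒ 12 + 13).** The O–Si bond of the phenol, the acetyl–O bond at C1 and the aroyl–O bond at C4 are cut in that order. Carrying the esters through ring closure is rejected, because zerovalent palladium could ionise the bis(acyloxy)ene. Diol 12 is free of protecting groups. The forward reactions must tell the two secondary allylic hydroxyls apart: the bulky aroyl donor 13 goes to the accessible C4–OH first, then the small acetyl group is forced onto neopentyl C1–OH.

**Ring (12 ⇒ 10 via 11).** The C7–C8 bond is cut, to be formed by B-alkyl Suzuki macrocyclisation of the alkenyl bromide and the terminal alkene of 10. Against its neighbours: ring-closing metathesis at C6=C7 would not control the E geometry of a trisubstituted alkene in an eleven-membered ring, and closure at C1–C2 would turn the three-component step into a macrocyclisation of a dianion. The precursor 10 is acyclic with both alkene geometries stored. The forward reaction must hydroborate only the monosubstituted alkene and couple with retention at C7.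

**Z-enediol (10 ⇒ 6 + 7 + 8 via 9).** The C3–CH3 and C1–C2 bonds are cut. One flask joins propargylic alcohol 6, methylmagnesium bromide 7 and neopentyl aldehyde 8, fixing the Z alkene through chelate 9. This is shorter than stepwise carbonyl additions plus a Z-selective olefination or semi-reduction. It is asked to give anti, regioselective carbometalation and to spare the alkenyl bromide and both remote alkenes.

**Configuration at C1.** Only 1,4-induction through the chelate is available. Oxidation and oxazaborolidine-catalysed reduction at C1 was weighed and set aside: the ketone is flanked by quaternary C11 on one side and by a Z-alkenyl group whose cis substituent (C4) blocks the other side, so a chiral Lewis acid has no preferred site. The plan isolates the 1S epimer 10 by chromatography. It keeps in reserve that C4, unlike C1, can be inverted during esterification, so either antipode of 5 can serve.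

**Alkynol (6 ⇒ 5 ⇒ 3 + 4; 3 ⇒ 2 ⇒ 1).** Lipase resolution of racemate 5 supplies the C4 stereocentre. Compound 5 comes from ethynyl Grignard 4 and aldehyde 3, which comes by oxidation of alcohol 2.
- The C7 unit needs halogen and methyl on the same carbon and hydrogen on C6. That is the outcome of syn-hydrometalation of the methyl-capped alkyne of 1 with the metal at the methyl terminus. Methylmetalation of a terminal C6≡C7 alkyne would put the methyl group on C6 and is not an option.
- The hydrozirconation is placed first because later it could not distinguish an internal alkyne from the monosubstituted alkene that arrives with 8.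
- Bromide is chosen over iodide because it must pass through the copper-catalysed Grignard step.

## Roads not taken

**Alternative 1: radical opening of caryophyllene oxide A1.**
- Cut: the cyclobutane bond between the two ring-fusion carbons, which converts the bicycle into the eleven-membered ring.
- Forward step: hydrogen-atom transfer from the iron hydride made from Fe(acac)3 and PhSiH3 to the exocyclic methylene gives a tertiary radical. β-Scission opens the four-membered ring and the resulting secondary radical is reduced, giving epoxide A2.
- Merits: one step from a cheap enantiopure terpene to the full C15 skeleton with the gem-dimethyl carbon, and no macrocyclisation. In economy of skeleton construction this road is clearly better than the chosen one.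
- Weak points: in A2 the C2=C3 alkene is E where the target needs Z, and C1 and C4 are unoxidised methylene groups. The target would require two stereocontrolled allylic oxygenations on a flexible ring, an alkene inversion, and deoxygenation of the epoxide to the C6=C7 alkene, which erases the only stereocentres.
- Comparison: the chosen plan is longer to the ring, but it delivers both oxygens, the Z geometry and the C4 configuration from the key step.

**Alternative 2: late double methylation at C11.**
- Cut: both C11–CH3 bonds.
- Forward step: two cycles of LDA and MeI on macrocyclic Z-enone A3 through its cross-conjugated enolate, giving A4.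
- Merits: the ring is closed on a less congested chain and the quaternary carbon comes from a cheap electrophile. Both C1 epimers of any earlier intermediate would converge on one ketone.
- Weak points: deprotonation must occur at C11 and not at C4, whose hydrogen is vinylogously activated and whose silyloxy group can be expelled. The Z enone and the C4 stereocentre are exposed to strong base twice, and the second methylation meets a hindered enolate. A4 still needs reduction of the doubly hindered C1 ketone to the 1S alcohol, the reduction judged unreliable above.
- Comparison: the chosen plan buys the quaternary carbon ready-made in aldehyde 8 and never exposes C4 to strong base. The price is a hindered C1 hydroxyl, which it turns to use for site selection.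

**Alternative 3: B-alkyl Suzuki macrocyclisation as the strategic step.**
- Cut: C7–C8.
- Forward step: hydroboration of the terminal alkene of the fully protected alkenyl iodide A5 with 9-BBN, then coupling with Pd(dppf)Cl2, AsPh3 and Cs2CO3, giving macrocycle A6.
- Merits: this is the more secure ring closure. The iodide couples at room temperature, no free hydroxyl meets palladium, and orthogonal PMB and silyl ethers place the two esters without any selectivity question.
- Weak points: it leaves open how the Z-enediol of A5 is assembled. It needs PMB etherification of the neopentyl C1 hydroxyl and an oxidative PMB removal beside electron-rich alkenes. It adds at least four protecting-group operations.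
- Comparison: the chosen plan keeps the same C7–C8 closure as step 6, but on the unprotected bromide 10. It trades some security for a one-flask assembly of the enediol and a shorter end-game. Its fallbacks for steps 6 and 7 retreat towards the protected format of A5 if needed.

Key step: step 5

Remark: locants C1–C11 are those of the ring in diol 12 (C1 acetoxy carbon, C4 aroyloxy carbon, C11 gem-dimethyl carbon); acid 13 is taken as a purchasable compound.

## Route

Step 1
Reactants: 1 pent-3-yn-1-ol
Product: 2 (3E)-4-bromopent-3-en-1-ol
Conditions: Cp2Zr(H)Cl (2.5 equiv), THF, rt → 45 °C; NBS, 0 °C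
Reagents that add atoms: N-bromosuccinimide, O=C1CCC(=O)N1Br
Why: Hydrozirconation–bromination: Zr–H adds syn across the methyl-capped alkyne (the first equivalent is consumed by the hydroxyl), and excess reagent with gentle heating equilibrates zirconium to the less hindered methyl terminus. NBS cleaves the C–Zr bond with retention, giving the E alkenyl bromide with bromine and methyl on the same carbon.

Step 2
Reactants: 2 (3E)-4-bromopent-3-en-1-ol
Product: 3 (3E)-4-bromopent-3-enal
Conditions: Dess–Martin periodinane, NaHCO3, CH2Cl2, 0 °C → rt; used crude
Reagents that add atoms: none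
Why: Dess–Martin oxidation under bicarbonate buffer gives the β,γ-unsaturated aldehyde without migration of the alkene into conjugation. The aldehyde is used at once.

Step 3
Reactants: 3 (3E)-4-bromopent-3-enal; 4 ethynylmagnesium bromide
Product: 5 rac-(5E)-6-bromohept-5-en-1-yn-3-ol
Conditions: THF, −78 → 0 °C
Reagents that add atoms: none
Why: 1,2-Addition of an alkynyl Grignard reagent to an aldehyde at low temperature should outrun enolisation; the alkenyl bromide is inert to the acetylide. The carbinol forms racemic.

Step 4
Reactants: 5 rac-(5E)-6-bromohept-5-en-1-yn-3-ol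
Product: 6 (3R,5E)-6-bromohept-5-en-1-yn-3-ol
Conditions: Amano lipase PS (Burkholderia cepacia), vinyl acetate, t-BuOMe, 30 °C, stopped just past half conversion
Reagents that add atoms: none
Why: Lipase-catalysed kinetic resolution by transesterification: by the empirical size rule for secondary alcohols (large group CH2CH=C(Br)CH3, medium group ethynyl) the S enantiomer should be acetylated faster, leaving the R alcohol. Running slightly past half conversion should bring it to high enantiopurity; this sets C4 of the target.

Step 5
Reactants: 6 (3R,5E)-6-bromohept-5-en-1-yn-3-ol; 7 methylmagnesium bromide; 8 2,2-dimethylpent-4-enal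
Product: 10 (5S,6Z,8R,10E)-11-bromo-4,4,7-trimethyldodeca-1,6,10-triene-5,8-diol, via oxamagnesacycle 9 (not isolated)
Conditions: 7 (2.4 equiv), CuI (15 mol%), Et2O–THF, −10 °C → rt; then 8 (1.6 equiv), −20 °C → rt
Reagents that add atoms: none
Why: MeMgBr first converts 6 into its magnesium alkoxide, and a methylcopper species formed from CuI and further MeMgBr adds across the terminal alkyne under alkoxide direction, delivering methyl to the alkyne carbon next to the carbinol (C3) and the metal to the terminal carbon (C2) from the opposite side. Copper-to-magnesium exchange then gives the five-membered oxamagnesacycle 9 (O, C4, C3, C2, Mg) and releases the catalyst, so the C2–Mg bond is held cis to C4. This chelated alkenyl Grignard reagent adds to the non-enolisable aldehyde 8 and forms C1–C2, the Z geometry of C2=C3 being fixed beforehand by the ring of 9. The closest known reaction type is the copper-catalysed anti-carbomagnesiation of propargylic alcohols with electrophilic capture of the cyclic alkenylmagnesium; no ring of the target is closed. C4 is carried over unchanged from 6, because no bond to it is made or broken. The new stereocentre C1 is controlled only by 1,4-induction from C4 through the chelate, which is expected to be weak and of unpredictable sense, so the 1S epimer 10 is separated from the 1R epimer by chromatography. The step needs regio- and anti-selectivity, both secured by the alkoxide chelate on a terminal propargylic alkyne, and chemoselectivity: an alkenyl bromide is not expected to couple with Grignard reagents under copper catalysis in ether at room temperature (the reason for bromide rather than iodide), and the two remote alkenes have no alkoxide within directing distance. Aldehyde 8 is used in excess to consume residual MeMgBr.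

Step 6
Reactants: 10 (5S,6Z,8R,10E)-11-bromo-4,4,7-trimethyldodeca-1,6,10-triene-5,8-diol
Product: 12 (1S,2Z,4R,6E)-3,7,11,11-tetramethylcycloundeca-2,6-diene-1,4-diol, via B-alkyl-9-BBN adduct 11 (not isolated)
Conditions: 9-BBN dimer (3.5 equiv), THF, rt; H2O; then slow addition to Pd(dppf)Cl2 (20 mol%), AsPh3, Cs2CO3, DMF–THF–H2O, 55 °C, high dilution
Reagents that add atoms: none
Why: B-alkyl Suzuki macrocyclisation: 9-BBN hydroborates only the monosubstituted alkene (boron on C8; excess reagent is taken up by the hydroxyls as borinates that hydrolyse in the basic medium). Zerovalent palladium formed from Pd(dppf)Cl2 inserts into the alkenyl C–Br bond and couples with the base-activated alkylborane with retention of the E geometry, closing the ring at C7–C8 far from both stereocentres. Aqueous carbonate keeps boron as borate, so the free allylic hydroxyls should not be activated toward ionisation, and slow addition at high dilution suppresses oligomerisation.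

Step 7
Reactants: 12 (1S,2Z,4R,6E)-3,7,11,11-tetramethylcycloundeca-2,6-diene-1,4-diol; 13 4-(tert-butyldimethylsilyloxy)benzoic acid
Product: 14 (1S,2Z,4R,6E)-1-hydroxy-3,7,11,11-tetramethylcycloundeca-2,6-dien-4-yl 4-(tert-butyldimethylsilyloxy)benzoate (locants of 12)
Conditions: EDC·HCl, DMAP, CH2Cl2, 0 °C → rt
Reagents that add atoms: none
Why: Steglich esterification: the C4 hydroxyl, flanked by a methylene group and the alkene, should be acylated, while the neopentyl C1 hydroxyl next to quaternary C11 reacts far more slowly with the bulky acylpyridinium ion. The C4–O bond is untouched, so configuration is retained.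

Step 8
Reactants: 14 (1S,2Z,4R,6E)-1-hydroxy-3,7,11,11-tetramethylcycloundeca-2,6-dien-4-yl 4-(tert-butyldimethylsilyloxy)benzoate
Product: 15 (1S,2Z,4R,6E)-1-acetoxy-3,7,11,11-tetramethylcycloundeca-2,6-dien-4-yl 4-(tert-butyldimethylsilyloxy)benzoate (locants of 12)
Conditions: Ac2O, DMAP, pyridine, CH2Cl2, rt → 40 °C
Reagents that add atoms: acetic anhydride, CC(=O)OC(C)=O
Why: DMAP-catalysed acetylation with the small electrophile acetic anhydride should reach the hindered C1 hydroxyl under mild forcing. The aryl silyl ether and the C4 ester are stable to amine bases.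

Step 9
Reactants: 15 (1S,2Z,4R,6E)-1-acetoxy-3,7,11,11-tetramethylcycloundeca-2,6-dien-4-yl 4-(tert-butyldimethylsilyloxy)benzoate
Product: 16 (1S,2Z,4R,6E)-1-acetoxy-3,7,11,11-tetramethylcycloundeca-2,6-dien-4-yl 4-hydroxybenzoate (locants of 12), CNP0246761.2
Conditions: TBAF, AcOH, THF, 0 °C
Reagents that add atoms: none
Why: Fluoride cleaves the aryl silyl ether rapidly. Acetic acid buffers the phenoxide, so neither ester should be transesterified and the doubly allylic system sees neither strong base nor strong acid.

## Compound list

1 | pent-3-yn-1-ol | CC#CCCO | starting material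
2 | (3E)-4-bromopent-3-en-1-ol | OCC/C=C(\C)Br | intermediate
3 | (3E)-4-bromopent-3-enal | O=CC/C=C(\C)Br | intermediate
4 | ethynylmagnesium bromide | C#C[Mg]Br | starting material
5 | rac-(5E)-6-bromohept-5-en-1-yn-3-ol | C#CC(O)C/C=C(\C)Br | intermediate
6 | (3R,5E)-6-bromohept-5-en-1-yn-3-ol | C#C[C@H](O)C/C=C(\C)Br | intermediate
7 | methylmagnesium bromide | C[Mg]Br | starting material
8 | 2,2-dimethylpent-4-enal | C=CCC(C)(C)C=O | starting material
9 | (5R)-5-[(2E)-3-bromobut-2-en-1-yl]-4-methyl-2,5-dihydro-1,2-oxamagnesole (further ligands on magnesium omitted) | CC1=C[Mg]O[C@@H]1C/C=C(\C)Br | intermediate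
10 | (5S,6Z,8R,10E)-11-bromo-4,4,7-trimethyldodeca-1,6,10-triene-5,8-diol | C=CCC(C)(C)[C@@H](O)/C=C(/C)[C@H](O)C/C=C(\C)Br | intermediate
11 | (2E,5R,6Z,8S)-12-(9-borabicyclo[3.3.1]nonan-9-yl)-2-bromo-6,9,9-trimethyldodeca-2,6-diene-5,8-diol (B-alkyl-9-BBN adduct of 10) | C1CCC2CCCC1B2CCCC(C)(C)[C@@H](O)/C=C(/C)[C@H](O)C/C=C(\C)Br | intermediate
12 | (1S,2Z,4R,6E)-3,7,11,11-tetramethylcycloundeca-2,6-diene-1,4-diol | O[C@H]1/C=C(/C)[C@H](O)C/C=C(\C)CCCC1(C)C | intermediate
13 | 4-(tert-butyldimethylsilyloxy)benzoic acid | CC(C)(C)[Si](C)(C)Oc1ccc(cc1)C(=O)O | starting material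
14 | (1S,2Z,4R,6E)-1-hydroxy-3,7,11,11-tetramethylcycloundeca-2,6-dien-4-yl 4-(tert-butyldimethylsilyloxy)benzoate | O[C@H]1/C=C(/C)[C@H](OC(=O)c2ccc(O[Si](C)(C)C(C)(C)C)cc2)C/C=C(\C)CCCC1(C)C | intermediate
15 | (1S,2Z,4R,6E)-1-acetoxy-3,7,11,11-tetramethylcycloundeca-2,6-dien-4-yl 4-(tert-butyldimethylsilyloxy)benzoate | CC(=O)O[C@H]1/C=C(/C)[C@H](OC(=O)c2ccc(O[Si](C)(C)C(C)(C)C)cc2)C/C=C(\C)CCCC1(C)C | intermediate
16 | (1S,2Z,4R,6E)-1-acetoxy-3,7,11,11-tetramethylcycloundeca-2,6-dien-4-yl 4-hydroxybenzoate | CC(=O)O[C@H]1/C=C(/C)[C@H](OC(=O)c2ccc(O)cc2)C/C=C(\C)CCCC1(C)C | target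

## Step count and least certain steps

Total steps: 9. Longest linear sequence: 9 steps (1 → 16); compounds 4, 7, 8 and 13 are purchased.

**Step 5 (key step).**
- Most likely to go wrong: low or adverse facial selectivity in the addition of 9 to 8. The C4 substituent is remote from the reacting carbon and the magnesium species is aggregated, so the 1S epimer may be the minor one. A smaller concern is slow methyl transfer to the alkenyl bromide if copper loading or temperature is raised.
- Fallback (sets out from 5, returns at 14): it uses the fact that C4 can be inverted while C1 cannot.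
  - (3S,5E)-6-Bromohept-5-en-1-yn-3-yl acetate F1, formed beside 6 in step 4, is methanolysed (K2CO3, MeOH) to (3S,5E)-6-bromohept-5-en-1-yn-3-ol F2.
  - The same carbomagnesiation with 7 and capture by 8, through the enantiomeric oxamagnesacycle F3, gives (5S,6Z,8S,10E)-11-bromo-4,4,7-trimethyldodeca-1,6,10-triene-5,8-diol F4. F4 is the major product if the like sense of induction prevails.
  - Hydroboration to the B-alkyl-9-BBN adduct F5 and ring closure as in step 6 give (1S,2Z,4S,6E)-3,7,11,11-tetramethylcycloundeca-2,6-diene-1,4-diol F6.
  - Mitsunobu esterification of F6 with 13 (PPh3, diisopropyl azodicarboxylate, THF) acylates only the C4 hydroxyl, with inversion, and delivers 14.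
  - Whichever sense the induction takes, one antipode of 5 therefore leads to the target.

**Step 6 (macrocyclisation).**
- Most likely to go wrong: slow oxidative addition of the trisubstituted alkenyl bromide at high dilution, so that oligomerisation and loss of the alkylborane compete with closure of a strained eleven-membered ring.
- Fallback (sets out from 10, returns at 12):
  - Silylation (TESOTf, 2,6-lutidine) gives the bis(triethylsilyl) ether F7.
  - Copper-catalysed halogen exchange (CuI, NaI, N,N′-dimethylethylenediamine, dioxane, 110 °C) gives the alkenyl iodide F8.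
  - Hydroboration gives the B-alkyl-9-BBN adduct F9, and coupling at room temperature with the same palladium system gives the bis-silylated macrocycle F10.
  - TBAF returns 12.

**Step 7 (site-selective aroylation).**
- Most likely to go wrong: insufficient discrimination between the two hydroxyls in the ring, whose conformation may shield C4–OH, leading to acylation at C1 or at both positions.
- Fallback (sets out from 10, returns at 15): differentiation is moved to the acyclic diol, where the steric difference is beyond doubt.
  - TBSCl and imidazole silylate only C4–OH to give the mono-silyl ether F11.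
  - Hydroboration (adduct F12) and ring closure give the C4-silylated macrocyclic alcohol F13.
  - Ac2O and DMAP give the C1 acetate F14.
  - HF·pyridine frees C4–OH to give the hydroxy acetate F15.
  - Steglich esterification with 13 gives 15.

**Step 1 (hydrozirconation–bromination).**
- Most likely to go wrong: delivery of zirconium to the alkyne carbon nearer the oxygen through the zirconium alkoxide, or incomplete equilibration, giving the wrong placement of bromine.
- Fallback (sets out from 1, returns at 2): the hydroxyl is masked so that only steric control operates.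
  - TBSCl and imidazole give tert-butyldimethyl(pent-3-yn-1-yloxy)silane F16.
  - Hydrozirconation–bromination gives {[(3E)-4-bromopent-3-en-1-yl]oxy}(tert-butyl)dimethylsilane F17.
  - TBAF gives 2.

## Further compounds

F1 | step 5 | (3S,5E)-6-bromohept-5-en-1-yn-3-yl acetate | C#C[C@@H](OC(C)=O)C/C=C(\C)Br
F2 | step 5 | (3S,5E)-6-bromohept-5-en-1-yn-3-ol | C#C[C@@H](O)C/C=C(\C)Br
F3 | step 5 | (5S)-5-[(2E)-3-bromobut-2-en-1-yl]-4-methyl-2,5-dihydro-1,2-oxamagnesole | CC1=C[Mg]O[C@H]1C/C=C(\C)Br
F4 | step 5 | (5S,6Z,8S,10E)-11-bromo-4,4,7-trimethyldodeca-1,6,10-triene-5,8-diol | C=CCC(C)(C)[C@@H](O)/C=C(/C)[C@@H](O)C/C=C(\C)Br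
F5 | step 5 | B-alkyl-9-BBN adduct of F4 | C1CCC2CCCC1B2CCCC(C)(C)[C@@H](O)/C=C(/C)[C@@H](O)C/C=C(\C)Br
F6 | step 5 | (1S,2Z,4S,6E)-3,7,11,11-tetramethylcycloundeca-2,6-diene-1,4-diol | O[C@H]1/C=C(/C)[C@@H](O)C/C=C(\C)CCCC1(C)C
F7 | step 6 | (5S,6Z,8R,10E)-11-bromo-4,4,7-trimethyl-5,8-bis(triethylsilyloxy)dodeca-1,6,10-triene | C=CCC(C)(C)[C@@H](O[Si](CC)(CC)CC)/C=C(/C)[C@H](O[Si](CC)(CC)CC)C/C=C(\C)Br
F8 | step 6 | (5S,6Z,8R,10E)-11-iodo-4,4,7-trimethyl-5,8-bis(triethylsilyloxy)dodeca-1,6,10-triene | C=CCC(C)(C)[C@@H](O[Si](CC)(CC)CC)/C=C(/C)[C@H](O[Si](CC)(CC)CC)C/C=C(\C)I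
F9 | step 6 | B-alkyl-9-BBN adduct of F8 | C1CCC2CCCC1B2CCCC(C)(C)[C@@H](O[Si](CC)(CC)CC)/C=C(/C)[C@H](O[Si](CC)(CC)CC)C/C=C(\C)I
F10 | step 6 | (1S,2Z,4R,6E)-3,7,11,11-tetramethyl-1,4-bis(triethylsilyloxy)cycloundeca-2,6-diene | CC[Si](CC)(CC)O[C@H]1/C=C(/C)[C@H](O[Si](CC)(CC)CC)C/C=C(\C)CCCC1(C)C
F11 | step 7 | (5S,6Z,8R,10E)-11-bromo-8-(tert-butyldimethylsilyloxy)-4,4,7-trimethyldodeca-1,6,10-trien-5-ol | C=CCC(C)(C)[C@@H](O)/C=C(/C)[C@H](O[Si](C)(C)C(C)(C)C)C/C=C(\C)Br
F12 | step 7 | B-alkyl-9-BBN adduct of F11 | C1CCC2CCCC1B2CCCC(C)(C)[C@@H](O)/C=C(/C)[C@H](O[Si](C)(C)C(C)(C)C)C/C=C(\C)Br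
F13 | step 7 | (1S,2Z,4R,6E)-4-(tert-butyldimethylsilyloxy)-3,7,11,11-tetramethylcycloundeca-2,6-dien-1-ol | O[C@H]1/C=C(/C)[C@H](O[Si](C)(C)C(C)(C)C)C/C=C(\C)CCCC1(C)C
F14 | step 7 | (1S,2Z,4R,6E)-4-(tert-butyldimethylsilyloxy)-3,7,11,11-tetramethylcycloundeca-2,6-dien-1-yl acetate | CC(=O)O[C@H]1/C=C(/C)[C@H](O[Si](C)(C)C(C)(C)C)C/C=C(\C)CCCC1(C)C
F15 | step 7 | (1S,2Z,4R,6E)-4-hydroxy-3,7,11,11-tetramethylcycloundeca-2,6-dien-1-yl acetate | CC(=O)O[C@H]1/C=C(/C)[C@H](O)C/C=C(\C)CCCC1(C)C
F16 | step 1 | tert-butyldimethyl(pent-3-yn-1-yloxy)silane | CC#CCCO[Si](C)(C)C(C)(C)C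
F17 | step 1 | {[(3E)-4-bromopent-3-en-1-yl]oxy}(tert-butyl)dimethylsilane | CC(C)(C)[Si](C)(C)OCC/C=C(\C)Br
A1 | alternative 1 | caryophyllene oxide | C[C@@]12CC[C@@H]3[C@H](CC3(C)C)C(=C)CC[C@H]1O2
A2 | alternative 1 | (2E)-9,10-dihydrohumula-2,6-diene 6,7-trans-epoxide | C[C@@]12CCCC(C)(C)C/C=C(\C)CC[C@H]1O2
A3 | alternative 2 | (2Z,4R,6E)-4-(tert-butyldimethylsilyloxy)-3,7-dimethylcycloundeca-2,6-dienone | O=C1/C=C(/C)[C@H](O[Si](C)(C)C(C)(C)C)C/C=C(\C)CCCC1
A4 | alternative 2 | (2Z,4R,6E)-4-(tert-butyldimethylsilyloxy)-3,7,11,11-tetramethylcycloundeca-2,6-dienone | O=C1/C=C(/C)[C@H](O[Si](C)(C)C(C)(C)C)C/C=C(\C)CCCC1(C)C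
A5 | alternative 3 | (5S,6Z,8R,10E)-8-(tert-butyldimethylsilyloxy)-11-iodo-5-(4-methoxybenzyloxy)-4,4,7-trimethyldodeca-1,6,10-triene | C=CCC(C)(C)[C@@H](OCc1ccc(OC)cc1)/C=C(/C)[C@H](O[Si](C)(C)C(C)(C)C)C/C=C(\C)I
A6 | alternative 3 | (1S,2Z,4R,6E)-4-(tert-butyldimethylsilyloxy)-1-(4-methoxybenzyloxy)-3,7,11,11-tetramethylcycloundeca-2,6-diene | COc1ccc(CO[C@H]2/C=C(/C)[C@H](O[Si](C)(C)C(C)(C)C)C/C=C(\C)CCCC2(C)C)cc1
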